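The oxolane is cut at O1–C2 and at C3–C4. O1, C5 (benzyl-bearing) and C4 (hydroxylated) form the α-alkoxy carbonyl unit of an aryl lactate, and C2, C3 and the CH2OH carbon are the β-, α- and carboxyl carbons of a cinnamate, so an anionic (3+2) annulation maps onto the ring.
Further cuts: the aryl–vinyl bond of the cinnamate (Heck), the C2'–C3' bond of the cis-dihydrobenzofuran (carbenoid C–H insertion into an aryl benzyl ether) and the aryl–CH2 bond of the lactate (aryl Grignard plus glycidate).
Forward: the dihydrofuran ring of the benzofuran is closed first (step 6), the acrylate is attached (step 9), the oxolane is formed last (step 11), then the ketone and ester are reduced and the protecting groups removed.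
Stereochemistry: C2'/C3' come from a chiral dirhodium carboxylate, C5 from methyl (S)-glycidate, C2 from C5 through the reversible oxa-Michael step, and C3/C4 together from a hydrogenation with dynamic kinetic resolution that is matched to the substrate.

Key step: step 11

Notation: ArBn = 4-(benzyloxy)-3-methoxyphenyl; DBF = the (2R,3R)-2-ArBn-3-[(tert-butyldimethylsilyloxy)methyl]-7-methoxy-2,3-dihydro-1-benzofuran-5-yl group (2,3-cis); the oxolane is numbered O1, C2 (aryl-bearing), C3, C4, C5 (benzyl-bearing), and primed locants refer to the dihydrobenzofuran.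
Assumption: the S-configured catalyst Rh2(S-PTTL)4 (dirhodium tetrakis[N-phthaloyl-(S)-tert-leucinate]) is taken to give the (2R,3S)-cis ester in step 6; if its sense of induction on this substrate is the opposite, Rh2(R-PTTL)4 is used with no other change.

Step 1
Reactants: 1 5-bromo-2-hydroxy-3-methoxybenzaldehyde; 2 [4-(benzyloxy)-3-methoxyphenyl]methanol
Product: 3 2-(ArBn-methoxy)-5-bromo-3-methoxybenzaldehyde
Conditions: PPh3, DIAD, THF, 0 °C → rt
Reagents that add atoms: none
Why: Mitsunobu etherification, in which the acidic salicylaldehyde-type phenol displaces the activated primary benzylic alcohol under neutral conditions, so the labile electron-rich benzyl halide need not be made.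

Step 2
Reactants: 3 2-(ArBn-methoxy)-5-bromo-3-methoxybenzaldehyde; 4 p-toluenesulfonylmethyl isocyanide (TosMIC)
Product: 6 2-[2-(ArBn-methoxy)-5-bromo-3-methoxyphenyl]acetonitrile, via N-(1-tosylvinyl)formamide 5 (not isolated)
Conditions: t-BuOK, DME, −40 °C; then MeOH, reflux
Reagents that add atoms: none
Why: van Leusen reductive cyanation, in which metalated TosMIC adds to the aldehyde, the oxazoline opens to the vinyl formamide, and methanolysis with loss of sulfinate gives ArCH2CN under basic conditions that spare the acid-sensitive benzyl aryl ether.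

Step 3
Reactants: 6 2-[2-(ArBn-methoxy)-5-bromo-3-methoxyphenyl]acetonitrile
Product: 7 2-[2-(ArBn-methoxy)-5-bromo-3-methoxyphenyl]acetic acid
Conditions: KOH, EtOH/H2O, reflux; then 1 M HCl, 0 °C
Reagents that add atoms: water, O; potassium hydroxide, [K+].[OH-]
Why: alkaline nitrile hydrolysis, to which the aryl ethers and the aryl bromide are inert, with acid met only briefly in the cold on liberation of the acid.

Step 4
Reactants: 7 2-[2-(ArBn-methoxy)-5-bromo-3-methoxyphenyl]acetic acid
Product: 8 methyl 2-[2-(ArBn-methoxy)-5-bromo-3-methoxyphenyl]acetate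
Conditions: MeI, K2CO3, DMF, rt
Reagents that add atoms: iodomethane, CI
Why: SN2 O-alkylation of the carboxylate, the only acidic site, gives the methyl ester without acid.

Step 5
Reactants: 8 methyl 2-[2-(ArBn-methoxy)-5-bromo-3-methoxyphenyl]acetate
Product: 9 methyl 2-[2-(ArBn-methoxy)-5-bromo-3-methoxyphenyl]-2-diazoacetate
Conditions: p-ABSA, DBU, MeCN, 0 °C → rt
Reagents that add atoms: 4-acetamidobenzenesulfonyl azide (p-ABSA), CC(=O)Nc1ccc(cc1)S(=O)(=O)N=[N+]=[N-]
Why: Regitz diazo transfer to the benzylic ester enolate is the standard entry to aryl diazoacetates, the precursors of donor/acceptor carbenoids.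

Step 6
Reactants: 9 methyl 2-[2-(ArBn-methoxy)-5-bromo-3-methoxyphenyl]-2-diazoacetate
Product: 10 methyl (2R,3S)-2-ArBn-5-bromo-7-methoxy-2,3-dihydro-1-benzofuran-3-carboxylate (2,3-cis)
Conditions: Rh2(S-PTTL)4 (1 mol %), toluene, −60 °C
Reagents that add atoms: none
Why: intramolecular 1,5 C–H insertion of the rhodium donor/acceptor carbenoid into the oxygen-activated benzylic methylene closes the dihydrofuran ring, and the chiral phthalimido-carboxylate ligand sphere is expected to set C2' and C3' together as the kinetic cis pair, as is known for 2-(benzyloxy)phenyl diazoacetates.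

Step 7
Reactants: 10 methyl (2R,3S)-2-ArBn-5-bromo-7-methoxy-2,3-dihydro-1-benzofuran-3-carboxylate
Product: 11 [(2R,3R)-2-ArBn-5-bromo-7-methoxy-2,3-dihydro-1-benzofuran-3-yl]methanol (2,3-cis)
Conditions: i-Bu2AlH, CH2Cl2, −78 → −20 °C
Reagents that add atoms: none
Why: ester reduction with the non-basic hydride i-Bu2AlH at low temperature removes the only epimerisable position (C3', α to the ester) before it can drift to the trans series and leaves the aryl bromide intact.

Step 8
Reactants: 11 [(2R,3R)-2-ArBn-5-bromo-7-methoxy-2,3-dihydro-1-benzofuran-3-yl]methanol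
Product: 12 (2R,3R)-2-ArBn-5-bromo-3-[(tert-butyldimethylsilyloxy)methyl]-7-methoxy-2,3-dihydro-1-benzofuran
Conditions: TBSCl, imidazole, DMF, rt
Reagents that add atoms: tert-butyl(chloro)dimethylsilane (TBSCl), CC(C)(C)[Si](C)(C)Cl
Why: silylation of the primary alcohol masks the only hydroxyl that could compete as an oxa-Michael donor in step 11.

Step 9
Reactants: 12 (2R,3R)-2-ArBn-5-bromo-3-[(tert-butyldimethylsilyloxy)methyl]-7-methoxy-2,3-dihydro-1-benzofuran; 13 methyl acrylate
Product: 14 methyl (2E)-3-DBF-prop-2-enoate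
Conditions: Pd(OAc)2 (5 mol %), P(o-tol)3, Et3N, DMF, 100 °C
Reagents that add atoms: none
Why: Mizoroki–Heck arylation of the acrylate by the unhindered aryl bromide gives the E-cinnamate through syn insertion and syn β-hydride elimination, and the substrate has no base-sensitive centre left.

Step 10
Reactants: 15 1-(benzyloxy)-4-bromo-2-methoxybenzene; 16 methyl (2S)-oxirane-2-carboxylate
Product: 18 methyl (2S)-3-ArBn-2-hydroxypropanoate, via aryl Grignard reagent 17 (not isolated)
Conditions: Mg, THF, 40 °C; then CuBr·SMe2 (10 mol %), 16, −40 °C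
Reagents that add atoms: none
Why: copper-catalysed Grignard opening of the glycidic ester takes place by SN2 attack at the unsubstituted CH2, faster than carbonyl addition at low temperature, and does not touch the C2–O bond, so the S configuration of 16 is carried into the lactate.

Step 11
Reactants: 18 methyl (2S)-3-ArBn-2-hydroxypropanoate; 14 methyl (2E)-3-DBF-prop-2-enoate
Product: 20 methyl (2S,3R,5S)-5-(ArBn-methyl)-2-DBF-4-oxooxolane-3-carboxylate, via open-chain oxa-Michael adduct 19 (not isolated)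
Conditions: NaH, THF/DMSO, 0 °C → rt; then AcOH
Reagents that add atoms: none
Why: NaH turns 18 into its sodium alkoxide, which adds reversibly to the β-carbon of cinnamate 14 (O1–C2 bond), and the ester enolate of adduct 19 then attacks the lactate ester carbonyl and expels methoxide (C3–C4 bond), after which deprotonation of the β-keto ester makes the sequence irreversible. The closest known reaction type is the base-mediated oxa-Michael–Dieckmann annulation of α-hydroxy esters with acrylates, crotonates and cinnamates to 4-oxotetrahydrofuran-3-carboxylates. The oxolane ring is closed in the second event by a 5-exo-trig Dieckmann condensation, the enolate carbon C3 attacking the exocyclic C=O of the lactate ester. C5 is the untouched lactate centre (the product rests as the C3–C4 enolate, so H-5 is not acidic), the new C2 centre is controlled by C5 because the reversibly formed adducts should funnel through the lower-lying 2,5-cis closure with aryl and benzyl both pseudo-equatorial, and the new C3 centre settles trans to the C2 aryl group through the enol on work-up. The step needs conjugate O-addition to win over lactate self-condensation and transesterification, which are reversible resting states whereas only the annulation is drained by enolate formation, and DMSO raises the alkoxide reactivity towards the electron-rich acceptor. The cis-dihydrobenzofuran has no acidic hydrogen (C3' carries CH2OTBS and the acrylate is meta to C3a), so it should pass unchanged.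

Step 12
Reactants: 20 methyl (2S,3R,5S)-5-(ArBn-methyl)-2-DBF-4-oxooxolane-3-carboxylate
Product: 21 methyl (2S,3S,4S,5S)-5-(ArBn-methyl)-2-DBF-4-hydroxyoxolane-3-carboxylate
Conditions: H2 (80 atm), RuCl2[(R)-BINAP] (2 mol %), CH2Cl2, 50 °C
Reagents that add atoms: none
Why: Noyori hydrogenation of a cyclic β-keto ester under dynamic kinetic resolution, in which C3 epimerises through the enol faster than reduction, the ester-chelated Ru–H delivers hydrogen to C4 on the ester-bearing face to give the 3,4-trans hydroxy ester, and (R)-BINAP is the antipode whose sense for cyclic β-keto esters corresponds to 4S, in line with the substrate's own bias (hydride anti to the C5 benzyl and C2 aryl groups, ester trans to aryl).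

Step 13
Reactants: 21 methyl (2S,3S,4S,5S)-5-(ArBn-methyl)-2-DBF-4-hydroxyoxolane-3-carboxylate
Product: 22 (2S,3S,4S,5S)-5-(ArBn-methyl)-2-DBF-3-(hydroxymethyl)oxolan-4-ol
Conditions: LiBH4, THF/MeOH, 0 °C → rt
Reagents that add atoms: none
Why: LiBH4 reduces the hydroxyl-activated ester to the primary alcohol under non-equilibrating conditions, so C3 keeps its configuration and the ethers are untouched.

Step 14
Reactants: 22 (2S,3S,4S,5S)-5-(ArBn-methyl)-2-DBF-3-(hydroxymethyl)oxolan-4-ol
Product: 23 (2S,3S,4S,5S)-5-(ArBn-methyl)-2-[(2R,3R)-2-ArBn-3-(hydroxymethyl)-7-methoxy-2,3-dihydro-1-benzofuran-5-yl]-3-(hydroxymethyl)oxolan-4-ol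
Conditions: Bu4NF, AcOH, THF, 0 °C → rt
Reagents that add atoms: none
Why: fluoride-induced desilylation, buffered with AcOH and carried out while both phenols are still benzylated, so that no phenoxide that could open a benzylic ether through a quinone methide is exposed.

Step 15
Reactants: 23 (2S,3S,4S,5S)-5-(ArBn-methyl)-2-[(2R,3R)-2-ArBn-3-(hydroxymethyl)-7-methoxy-2,3-dihydro-1-benzofuran-5-yl]-3-(hydroxymethyl)oxolan-4-ol
Product: 24 (2S,3S,4S,5S)-2-[(2R,3R)-2-(4-hydroxy-3-methoxyphenyl)-3-(hydroxymethyl)-7-methoxy-2,3-dihydro-1-benzofuran-5-yl]-5-[(4-hydroxy-3-methoxyphenyl)methyl]-3-(hydroxymethyl)oxolan-4-ol (target)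
Conditions: H2 (1 atm), Pd/C (10 %), EtOAc, rt
Reagents that add atoms: none
Why: hydrogenolysis of the two aryl benzyl ethers, whose ArO–CH2Ph bonds should cleave much faster than the ring benzylic C–O bonds of the dihydrobenzofuran and the oxolane, under neutral conditions that do not epimerise the cis-dihydrobenzofuran.

Compound list
1 | 5-bromo-2-hydroxy-3-methoxybenzaldehyde | COc1cc(Br)cc(C=O)c1O | starting material
2 | [4-(benzyloxy)-3-methoxyphenyl]methanol | COc1cc(CO)ccc1OCc1ccccc1 | starting material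
3 | 2-{[4-(benzyloxy)-3-methoxyphenyl]methoxy}-5-bromo-3-methoxybenzaldehyde | COc1cc(Br)cc(C=O)c1OCc1ccc(OCc2ccccc2)c(OC)c1 | intermediate
4 | p-toluenesulfonylmethyl isocyanide (TosMIC) | Cc1ccc(cc1)S(=O)(=O)C[N+]#[C-] | starting material
5 | N-[2-(2-{[4-(benzyloxy)-3-methoxyphenyl]methoxy}-5-bromo-3-methoxyphenyl)-1-(4-methylbenzenesulfonyl)ethenyl]formamide (potassium salt in the flask) | O=CNC(=Cc1cc(Br)cc(OC)c1OCc1ccc(OCc2ccccc2)c(OC)c1)S(=O)(=O)c1ccc(C)cc1 | intermediate
6 | 2-(2-{[4-(benzyloxy)-3-methoxyphenyl]methoxy}-5-bromo-3-methoxyphenyl)acetonitrile | N#CCc1cc(Br)cc(OC)c1OCc1ccc(OCc2ccccc2)c(OC)c1 | intermediate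
7 | 2-(2-{[4-(benzyloxy)-3-methoxyphenyl]methoxy}-5-bromo-3-methoxyphenyl)acetic acid | OC(=O)Cc1cc(Br)cc(OC)c1OCc1ccc(OCc2ccccc2)c(OC)c1 | intermediate
8 | methyl 2-(2-{[4-(benzyloxy)-3-methoxyphenyl]methoxy}-5-bromo-3-methoxyphenyl)acetate | COC(=O)Cc1cc(Br)cc(OC)c1OCc1ccc(OCc2ccccc2)c(OC)c1 | intermediate
9 | methyl 2-(2-{[4-(benzyloxy)-3-methoxyphenyl]methoxy}-5-bromo-3-methoxyphenyl)-2-diazoacetate | COC(=O)C(=[N+]=[N-])c1cc(Br)cc(OC)c1OCc1ccc(OCc2ccccc2)c(OC)c1 | intermediate
10 | methyl (2R,3S)-2-[4-(benzyloxy)-3-methoxyphenyl]-5-bromo-7-methoxy-2,3-dihydro-1-benzofuran-3-carboxylate (2,3-cis) | Brc1cc(OC)c2c(c1)[C@H](C(=O)OC)[C@H](c1ccc(OCc3ccccc3)c(OC)c1)O2 | intermediate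
11 | [(2R,3R)-2-[4-(benzyloxy)-3-methoxyphenyl]-5-bromo-7-methoxy-2,3-dihydro-1-benzofuran-3-yl]methanol (2,3-cis) | Brc1cc(OC)c2c(c1)[C@H](CO)[C@H](c1ccc(OCc3ccccc3)c(OC)c1)O2 | intermediate
12 | tert-butyl{[(2R,3R)-2-[4-(benzyloxy)-3-methoxyphenyl]-5-bromo-7-methoxy-2,3-dihydro-1-benzofuran-3-yl]methoxy}dimethylsilane | Brc1cc(OC)c2c(c1)[C@H](CO[Si](C)(C)C(C)(C)C)[C@H](c1ccc(OCc3ccccc3)c(OC)c1)O2 | intermediate
13 | methyl acrylate | COC(=O)C=C | starting material
14 | methyl (2E)-3-[(2R,3R)-2-[4-(benzyloxy)-3-methoxyphenyl]-3-({[tert-butyl(dimethyl)silyl]oxy}methyl)-7-methoxy-2,3-dihydro-1-benzofuran-5-yl]prop-2-enoate | COC(=O)/C=C/c1cc(OC)c2c(c1)[C@H](CO[Si](C)(C)C(C)(C)C)[C@H](c1ccc(OCc3ccccc3)c(OC)c1)O2 | intermediate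
15 | 1-(benzyloxy)-4-bromo-2-methoxybenzene | COc1cc(Br)ccc1OCc1ccccc1 | starting material
16 | methyl (2S)-oxirane-2-carboxylate (methyl (S)-glycidate) | COC(=O)[C@@H]1CO1 | starting material
17 | [4-(benzyloxy)-3-methoxyphenyl]magnesium bromide | COc1cc([Mg]Br)ccc1OCc1ccccc1 | intermediate
18 | methyl (2S)-3-[4-(benzyloxy)-3-methoxyphenyl]-2-hydroxypropanoate | COc1cc(C[C@H](O)C(=O)OC)ccc1OCc1ccccc1 | intermediate
19 | methyl (3S)-3-{[(2S)-3-[4-(benzyloxy)-3-methoxyphenyl]-1-methoxy-1-oxopropan-2-yl]oxy}-3-[(2R,3R)-2-[4-(benzyloxy)-3-methoxyphenyl]-3-({[tert-butyl(dimethyl)silyl]oxy}methyl)-7-methoxy-2,3-dihydro-1-benzofuran-5-yl]propanoate (sodium ester enolate in the flask) | COC(=O)C[C@H](O[C@@H](Cc1ccc(OCc2ccccc2)c(OC)c1)C(=O)OC)c1cc(OC)c2c(c1)[C@H](CO[Si](C)(C)C(C)(C)C)[C@H](c1ccc(OCc3ccccc3)c(OC)c1)O2 | intermediate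
20 | methyl (2S,3R,5S)-5-{[4-(benzyloxy)-3-methoxyphenyl]methyl}-2-[(2R,3R)-2-[4-(benzyloxy)-3-methoxyphenyl]-3-({[tert-butyl(dimethyl)silyl]oxy}methyl)-7-methoxy-2,3-dihydro-1-benzofuran-5-yl]-4-oxooxolane-3-carboxylate (keto form; C3 labile through the enol) | COc1cc(C[C@@H]2O[C@H](c3cc(OC)c4c(c3)[C@H](CO[Si](C)(C)C(C)(C)C)[C@H](c3ccc(OCc5ccccc5)c(OC)c3)O4)[C@@H](C(=O)OC)C2=O)ccc1OCc1ccccc1 | intermediate
21 | methyl (2S,3S,4S,5S)-5-{[4-(benzyloxy)-3-methoxyphenyl]methyl}-2-[(2R,3R)-2-[4-(benzyloxy)-3-methoxyphenyl]-3-({[tert-butyl(dimethyl)silyl]oxy}methyl)-7-methoxy-2,3-dihydro-1-benzofuran-5-yl]-4-hydroxyoxolane-3-carboxylate | COc1cc(C[C@@H]2O[C@H](c3cc(OC)c4c(c3)[C@H](CO[Si](C)(C)C(C)(C)C)[C@H](c3ccc(OCc5ccccc5)c(OC)c3)O4)[C@@H](C(=O)OC)[C@@H]2O)ccc1OCc1ccccc1 | intermediate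
22 | (2S,3S,4S,5S)-5-{[4-(benzyloxy)-3-methoxyphenyl]methyl}-2-[(2R,3R)-2-[4-(benzyloxy)-3-methoxyphenyl]-3-({[tert-butyl(dimethyl)silyl]oxy}methyl)-7-methoxy-2,3-dihydro-1-benzofuran-5-yl]-3-(hydroxymethyl)oxolan-4-ol | COc1cc(C[C@@H]2O[C@H](c3cc(OC)c4c(c3)[C@H](CO[Si](C)(C)C(C)(C)C)[C@H](c3ccc(OCc5ccccc5)c(OC)c3)O4)[C@@H](CO)[C@@H]2O)ccc1OCc1ccccc1 | intermediate
23 | (2S,3S,4S,5S)-5-{[4-(benzyloxy)-3-methoxyphenyl]methyl}-2-[(2R,3R)-2-[4-(benzyloxy)-3-methoxyphenyl]-3-(hydroxymethyl)-7-methoxy-2,3-dihydro-1-benzofuran-5-yl]-3-(hydroxymethyl)oxolan-4-ol | COc1cc(C[C@@H]2O[C@H](c3cc(OC)c4c(c3)[C@H](CO)[C@H](c3ccc(OCc5ccccc5)c(OC)c3)O4)[C@@H](CO)[C@@H]2O)ccc1OCc1ccccc1 | intermediate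
24 | (2S,3S,4S,5S)-2-[(2R,3R)-2-(4-hydroxy-3-methoxyphenyl)-3-(hydroxymethyl)-7-methoxy-2,3-dihydro-1-benzofuran-5-yl]-5-[(4-hydroxy-3-methoxyphenyl)methyl]-3-(hydroxymethyl)oxolan-4-ol (CNP0179668.1) | COc1cc(C[C@@H]2O[C@H](c3cc(OC)c4c(c3)[C@H](CO)[C@H](c3ccc(O)c(OC)c3)O4)[C@@H](CO)[C@@H]2O)ccc1O | target

Total step count: 15. Longest linear sequence: 14 steps (steps 1–9 and 11–15, from 1 to 24); step 10 supplies the lactate branch.

Steps most likely to fail

Step 11. Conjugate addition of the alkoxide to a cinnamate deactivated by the para ring oxygen may be slow relative to retro-addition and lactate self-condensation, and the 2,5-cis preference at C2 may be modest. The fallback forms the O1–C2 bond through an oxocarbenium ion, which the same electron-rich arene stabilises. It sets out from 12 and 18. Bromine–lithium exchange of 12 (n-BuLi, THF, −78 °C) and formylation with DMF should give (2R,3R)-2-ArBn-3-[(tert-butyldimethylsilyloxy)methyl]-7-methoxy-2,3-dihydro-1-benzofuran-5-carbaldehyde F1. Silylation of 18 (TMSCl, imidazole, CH2Cl2) gives methyl (2S)-3-ArBn-2-[(trimethylsilyl)oxy]propanoate F2. F1, F2 and 1-methoxy-1-(trimethylsilyloxy)ethene are combined with catalytic TMSOTf in CH2Cl2 at −78 °C (acetal formation followed by a Mukaiyama aldol-type substitution). This should give the open-chain ether diester 19 together with the benzylic epimer of 19 F3. Treatment of the mixture with t-BuOK in THF at 0 °C (Dieckmann condensation, with retro-Michael/Michael equilibration of the benzylic centre) comes back to the route at 20.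

Step 12. Hydrogen uptake by the hindered keto ester may be slow, or reduction may occur from the wrong face or out of the wrong C3 epimer, so that C3/C4 diastereomers form. The fallback replaces catalyst control by internal hydride delivery from a C3 hydroxymethyl group and sets out from 20. TBSOTf and Et3N in CH2Cl2 give the 4-silyl enol ether of 20 F4. i-Bu2AlH at −78 °C reduces its ester to the 3-(hydroxymethyl) enol silyl ether F5. Bu4NF buffered with AcOH removes both silyl groups and liberates (2S,3R,5S)-5-(ArBn-methyl)-2-[(2R,3R)-2-ArBn-3-(hydroxymethyl)-7-methoxy-2,3-dihydro-1-benzofuran-5-yl]-3-(hydroxymethyl)oxolan-4-one F6, in which C3 settles trans to the C2 aryl group. Me4NBH(OAc)3 in MeCN/AcOH at −20 °C (Evans–Saksena reduction) then delivers hydride to C4 from the face of the C3 CH2OH group. The resulting 3,4-trans diol comes back to the route at 23.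

Step 6. The methoxy group next to the ether oxygen may change the conformation of the benzyloxy arm and erode enantio- or cis-selectivity in the insertion, and carbenoid dimerisation may compete. The fallback is resolution in place of catalyst control and sets out from 11 of insufficient enantiomeric purity. Esterification with (S)-2-methoxy-2-phenylacetic acid (DCC, DMAP, CH2Cl2) gives the (S)-O-methylmandelate of 11 F7 and the (S)-O-methylmandelate of the enantiomer of 11 F8. These are separated by chromatography or crystallisation. Methanolysis of F7 (K2CO3, MeOH) comes back to the route at enantiopure 11.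

Further compounds
F1 | step 11 | (2R,3R)-2-[4-(benzyloxy)-3-methoxyphenyl]-3-({[tert-butyl(dimethyl)silyl]oxy}methyl)-7-methoxy-2,3-dihydro-1-benzofuran-5-carbaldehyde | O=Cc1cc(OC)c2c(c1)[C@H](CO[Si](C)(C)C(C)(C)C)[C@H](c1ccc(OCc3ccccc3)c(OC)c1)O2
F2 | step 11 | methyl (2S)-3-[4-(benzyloxy)-3-methoxyphenyl]-2-[(trimethylsilyl)oxy]propanoate | COc1cc(C[C@H](O[Si](C)(C)C)C(=O)OC)ccc1OCc1ccccc1
F3 | step 11 | benzylic (3R) epimer of 19 | COC(=O)C[C@@H](O[C@@H](Cc1ccc(OCc2ccccc2)c(OC)c1)C(=O)OC)c1cc(OC)c2c(c1)[C@H](CO[Si](C)(C)C(C)(C)C)[C@H](c1ccc(OCc3ccccc3)c(OC)c1)O2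
F4 | step 12 | methyl 5-(ArBn-methyl)-2-DBF-4-[(tert-butyldimethylsilyl)oxy]-2,5-dihydrofuran-3-carboxylate (2,5-cis as in 20) | COc1cc(C[C@@H]2O[C@H](c3cc(OC)c4c(c3)[C@H](CO[Si](C)(C)C(C)(C)C)[C@H](c3ccc(OCc5ccccc5)c(OC)c3)O4)C(C(=O)OC)=C2O[Si](C)(C)C(C)(C)C)ccc1OCc1ccccc1
F5 | step 12 | [5-(ArBn-methyl)-2-DBF-4-[(tert-butyldimethylsilyl)oxy]-2,5-dihydrofuran-3-yl]methanol (2,5-cis as in 20) | COc1cc(C[C@@H]2O[C@H](c3cc(OC)c4c(c3)[C@H](CO[Si](C)(C)C(C)(C)C)[C@H](c3ccc(OCc5ccccc5)c(OC)c3)O4)C(CO)=C2O[Si](C)(C)C(C)(C)C)ccc1OCc1ccccc1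
F6 | step 12 | (2S,3R,5S)-5-{[4-(benzyloxy)-3-methoxyphenyl]methyl}-2-[(2R,3R)-2-[4-(benzyloxy)-3-methoxyphenyl]-3-(hydroxymethyl)-7-methoxy-2,3-dihydro-1-benzofuran-5-yl]-3-(hydroxymethyl)oxolan-4-one | COc1cc(C[C@@H]2O[C@H](c3cc(OC)c4c(c3)[C@H](CO)[C@H](c3ccc(OCc5ccccc5)c(OC)c3)O4)[C@@H](CO)C2=O)ccc1OCc1ccccc1
F7 | step 6 | [(2R,3R)-2-[4-(benzyloxy)-3-methoxyphenyl]-5-bromo-7-methoxy-2,3-dihydro-1-benzofuran-3-yl]methyl (2S)-2-methoxy-2-phenylacetate | Brc1cc(OC)c2c(c1)[C@H](COC(=O)[C@@H](OC)c1ccccc1)[C@H](c1ccc(OCc3ccccc3)c(OC)c1)O2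
F8 | step 6 | [(2S,3S)-2-[4-(benzyloxy)-3-methoxyphenyl]-5-bromo-7-methoxy-2,3-dihydro-1-benzofuran-3-yl]methyl (2S)-2-methoxy-2-phenylacetate | Brc1cc(OC)c2c(c1)[C@@H](COC(=O)[C@@H](OC)c1ccccc1)[C@@H](c1ccc(OCc3ccccc3)c(OC)c1)O2
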